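**Retrosynthetic overview**
1. Chromene numbering is used (O1, C2, C3, C4, C4a, C5–C8, C8a). Late disconnections: C5–OH from C5–F (SNAr ortho to the diketone); the C6 diketone from C6–H lithiation, an oxalic bis-Weinreb amide and a 4-oxyphenyl Grignard reagent; C3=C4 from a chroman-4-ol.
2. Key disconnection: pyran ring B is opened at C3–C4 and at O1–C8a, and the C8–prenyl bond is cut with them, leaving 2,6-difluoro-4-methoxybenzaldehyde, the four-carbon dianion LiCH2C(CH3)2OLi and prenyl bromide.
3. Forward, in one pot: the carbanion adds to CHO (C3–C4); lithiation between F and OMe and loss of LiF give the C8–C8a aryne; the tethered tertiary alkoxide closes on C8a (O1–C8a); the C8 carbanion takes the prenyl group.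
4. Enabling feature: ring A is a 1,3,5-trioxygenated benzene in which C4a (carrying the C4 handle) lies between two oxygen-bearing carbons (C8a with O1, C5 with OH), and C7–OMe lies between C8 and C6. This mirror pattern maps onto a symmetric difluoroarene: the C7 methoxy acidifies C8–H next to the C8a fluoride and steers the alkoxide to C8a, and the second fluoride later directs lithiation to C6 and serves as latent C5–OH.
5. Ring order: ring A (arene) and ring C (4-hydroxyphenyl) are bought; ring B (pyran) is the only ring formed, in step 1.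

Key step: step 1

Assumption: the target has no stereocentre. The C4 carbinol centre of 5–10, the hemiaminal centres of 15 and 16 and the acetal centre of the THP group are racemic, and all are removed before the end.

**Step 1**
Reactants: 1 2,6-difluoro-4-methoxybenzaldehyde; 2 1-chloro-2-methylpropan-2-ol; 3 1-bromo-3-methylbut-2-ene (prenyl bromide)
Product: 9 rac-5-fluoro-7-methoxy-2,2-dimethyl-8-(3-methylbut-2-en-1-yl)-3,4-dihydro-2H-chromen-4-ol, via dilithio reagent 4 (not isolated), via dilithium diolate 5 (not isolated), via ring-lithiated diolate 6 (not isolated), via aryne 7 (not isolated), via C8-lithiated chromanolate 8 (not isolated)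
Conditions: 2, n-BuLi (1 equiv), THF, −78 °C, then LiC10H8 (lithium naphthalenide, 2 equiv), −78 °C; add 1, −78 °C; s-BuLi (1.0 equiv), −78 → −20 °C; recool, CuBr·SMe2 (10 mol%), 3, −78 → 0 °C; aq NH4Cl
Reagents that add atoms: 1-chloro-2-methylpropan-2-ol (2), CC(C)(O)CCl; 1-bromo-3-methylbut-2-ene (3), CC(C)=CCBr
Why: The primary carbanion of 4 should add to the aldehyde of 1 (C3–C4 bond); s-BuLi then removes one of the two equivalent ring protons lying between F and OMe, and on warming the 2-fluoroaryllithium 6 loses LiF to give aryne 7, whose carbon next to the side chain is attacked by the tethered tertiary lithium alkoxide (O1–C8a bond), leaving a carbanion on C8 that is prenylated under CuBr·SMe2 catalysis. The closest known reaction types are the addition of β-oxido alkyllithiums (from chlorohydrin alkoxides by reductive chlorine–lithium exchange) to aldehydes, fluorine-directed ortho-lithiation with aryne formation, ring closure of an aryne by a tethered heteroatom nucleophile with electrophilic quench of the resulting aryllithium, and copper-catalysed allylation of aryllithiums. Ring B closes in a 6-exo-dig mode with the alkoxide entering in the plane of the arene; closure by the benzylic alkoxide would need a four-membered ring and attack at the distal aryne carbon a meta-bridged ring, so neither competes. The only new stereocentre is the C4 carbinol, formed without control as a racemate and erased by the dehydration of step 2. The selectivities needed are secured by the substrate: its mirror symmetry makes both ring CH sites equivalent, lithium sits ortho to only one fluorine so the second fluorine is kept, the methoxy group next to the distal aryne carbon favours a carbanion ortho to OMe (attack at C8a), and the doubly ortho-substituted aryl nucleophile attacks prenyl bromide at CH2 and not at the tertiary terminus.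

**Step 2**
Reactants: 9 rac-5-fluoro-7-methoxy-2,2-dimethyl-8-(3-methylbut-2-en-1-yl)-3,4-dihydro-2H-chromen-4-ol
Product: 11 5-fluoro-7-methoxy-2,2-dimethyl-8-(3-methylbut-2-en-1-yl)-2H-chromene, via mesylate 10 (not isolated)
Conditions: MsCl, Et3N, CH2Cl2, 0 → 40 °C
Reagents that add atoms: none
Why: Mesylation of the electron-rich benzylic alcohol (para-methoxy, ortho-alkoxy) and amine-induced loss of methanesulfonate (elimination) should give the conjugated 2H-chromene without acid, which would endanger the prenyl and chromene double bonds.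

**Step 3**
Reactants: 11 5-fluoro-7-methoxy-2,2-dimethyl-8-(3-methylbut-2-en-1-yl)-2H-chromene; 12 N,N'-dimethoxy-N,N'-dimethyloxamide; 13 4-(tetrahydro-2H-pyran-2-yloxy)phenylmagnesium bromide (racemic, commercial THF solution)
Product: 18 1-[5-fluoro-7-methoxy-2,2-dimethyl-8-(3-methylbut-2-en-1-yl)-2H-chromen-6-yl]-2-(4-hydroxyphenyl)ethane-1,2-dione, via aryllithium 14 (not isolated), via mono-adduct 15 (not isolated), via bis-adduct 16 (not isolated), via THP-protected diketone 17 (not isolated)
Conditions: LiTMP (lithium 2,2,6,6-tetramethylpiperidide), THF, −78 °C; 12 (1.1 equiv), −78 °C; 13 (2.5 equiv), −78 → 0 °C; 2 M HCl, THF, rt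
Reagents that add atoms: N,N'-dimethoxy-N,N'-dimethyloxamide (12), CON(C)C(=O)C(=O)N(C)OC; 4-(tetrahydro-2H-pyran-2-yloxy)phenylmagnesium bromide (13), Br[Mg]c1ccc(OC2CCCCO2)cc1
Why: Amide-base ortho-lithiation at the only ring C–H (C6, flanked by F and OMe) gives 14, which is acylated by 12 to a chelated tetrahedral adduct that masks the first ketone while Grignard reagent 13 adds to the second amide (sequential Weinreb ketone synthesis to an unsymmetrical 1,2-diketone); the acidic quench should collapse both adducts and hydrolyse the THP acetal.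

**Step 4**
Reactants: 18 1-[5-fluoro-7-methoxy-2,2-dimethyl-8-(3-methylbut-2-en-1-yl)-2H-chromen-6-yl]-2-(4-hydroxyphenyl)ethane-1,2-dione; 19 2-(methylsulfonyl)ethanol
Product: 21 1-[5-hydroxy-7-methoxy-2,2-dimethyl-8-(3-methylbut-2-en-1-yl)-2H-chromen-6-yl]-2-(4-hydroxyphenyl)ethane-1,2-dione (CNP0184805.0), via sulfonylethyl ether 20 (not isolated)
Conditions: 19 (1.5 equiv), NaH (4 equiv), DMF, 0 °C → rt; 1 M HCl
Reagents that add atoms: 2-(methylsulfonyl)ethanol (19), CS(=O)(=O)CCO
Why: Nucleophilic aromatic substitution of the fluoride ortho to the diketone carbonyl by the alkoxide of 19, followed by E1cB loss of methyl vinyl sulfone (a hydroxide surrogate), should unveil the hydrogen-bonded C5 phenol; the 4'-phenoxide formed first deactivates the distal carbonyl, and hydroxide, which could trigger a benzilic acid rearrangement, is avoided.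

**Compound list**
1 | 2,6-difluoro-4-methoxybenzaldehyde | COc1cc(F)c(C=O)c(F)c1 | starting material
2 | 1-chloro-2-methylpropan-2-ol | CC(C)(O)CCl | starting material
3 | 1-bromo-3-methylbut-2-ene (prenyl bromide) | CC(C)=CCBr | starting material
4 | lithium 1-lithio-2-methylpropan-2-olate (formed in the flask) | [Li]CC(C)(C)O[Li] | intermediate
5 | rac-dilithium 1-(2,6-difluoro-4-methoxyphenyl)-3-methylbutane-1,3-diolate (formed in the flask) | COc1cc(F)c(C(O[Li])CC(C)(C)O[Li])c(F)c1 | intermediate
6 | rac-dilithium 1-(2,6-difluoro-3-lithio-4-methoxyphenyl)-3-methylbutane-1,3-diolate (formed in the flask) | COc1cc(F)c(C(O[Li])CC(C)(C)O[Li])c(F)c1[Li] | intermediate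
7 | rac-dilithium 1-(6-fluoro-4-methoxy-2,3-didehydrophenyl)-3-methylbutane-1,3-diolate, the aryne (formed in the flask) | COC1=CC(F)=C(C(O[Li])CC(C)(C)O[Li])C#C1 | intermediate
8 | rac-lithium 5-fluoro-8-lithio-7-methoxy-2,2-dimethyl-3,4-dihydro-2H-chromen-4-olate (formed in the flask) | COc1cc(F)c2C(O[Li])CC(C)(C)Oc2c1[Li] | intermediate
9 | rac-5-fluoro-7-methoxy-2,2-dimethyl-8-(3-methylbut-2-en-1-yl)-3,4-dihydro-2H-chromen-4-ol | COc1cc(F)c2C(O)CC(C)(C)Oc2c1CC=C(C)C | intermediate
10 | rac-5-fluoro-7-methoxy-2,2-dimethyl-8-(3-methylbut-2-en-1-yl)-3,4-dihydro-2H-chromen-4-yl methanesulfonate (formed in the flask) | COc1cc(F)c2C(OS(C)(=O)=O)CC(C)(C)Oc2c1CC=C(C)C | intermediate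
11 | 5-fluoro-7-methoxy-2,2-dimethyl-8-(3-methylbut-2-en-1-yl)-2H-chromene | COc1cc(F)c2C=CC(C)(C)Oc2c1CC=C(C)C | intermediate
12 | N,N'-dimethoxy-N,N'-dimethyloxamide | CON(C)C(=O)C(=O)N(C)OC | starting material
13 | 4-(tetrahydro-2H-pyran-2-yloxy)phenylmagnesium bromide (racemic) | Br[Mg]c1ccc(OC2CCCCO2)cc1 | starting material
14 | [5-fluoro-7-methoxy-2,2-dimethyl-8-(3-methylbut-2-en-1-yl)-2H-chromen-6-yl]lithium (formed in the flask) | COc1c([Li])c(F)c2C=CC(C)(C)Oc2c1CC=C(C)C | intermediate
15 | racemic lithium alkoxide of the tetrahedral mono-adduct of 14 and 12 (formed in the flask) | COc1c(C(O[Li])(N(C)OC)C(=O)N(C)OC)c(F)c2C=CC(C)(C)Oc2c1CC=C(C)C | intermediate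
16 | lithium bromomagnesium bis-alkoxide of the double tetrahedral adduct, mixture of diastereomers (formed in the flask) | COc1c(C(O[Li])(N(C)OC)C(O[Mg]Br)(N(C)OC)c3ccc(OC4CCCCO4)cc3)c(F)c2C=CC(C)(C)Oc2c1CC=C(C)C | intermediate
17 | rac-1-[5-fluoro-7-methoxy-2,2-dimethyl-8-(3-methylbut-2-en-1-yl)-2H-chromen-6-yl]-2-[4-(tetrahydro-2H-pyran-2-yloxy)phenyl]ethane-1,2-dione (formed in the flask) | COc1c(C(=O)C(=O)c3ccc(OC4CCCCO4)cc3)c(F)c2C=CC(C)(C)Oc2c1CC=C(C)C | intermediate
18 | 1-[5-fluoro-7-methoxy-2,2-dimethyl-8-(3-methylbut-2-en-1-yl)-2H-chromen-6-yl]-2-(4-hydroxyphenyl)ethane-1,2-dione | COc1c(C(=O)C(=O)c3ccc(O)cc3)c(F)c2C=CC(C)(C)Oc2c1CC=C(C)C | intermediate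
19 | 2-(methylsulfonyl)ethanol | CS(=O)(=O)CCO | starting material
20 | sodium 4-(2-{7-methoxy-2,2-dimethyl-8-(3-methylbut-2-en-1-yl)-5-[2-(methylsulfonyl)ethoxy]-2H-chromen-6-yl}-2-oxoacetyl)phenolate (formed in the flask) | COc1c(C(=O)C(=O)c3ccc(O[Na])cc3)c(OCCS(C)(=O)=O)c2C=CC(C)(C)Oc2c1CC=C(C)C | intermediate
21 | 1-[5-hydroxy-7-methoxy-2,2-dimethyl-8-(3-methylbut-2-en-1-yl)-2H-chromen-6-yl]-2-(4-hydroxyphenyl)ethane-1,2-dione (CNP0184805.0) | COc1c(CC=C(C)C)c2c(c(O)c1C(=O)C(=O)c1ccc(O)cc1)C=CC(C)(C)O2 | target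

**Step count and risks**
Total step count: 4. Longest linear sequence: 4 steps (1 → 9 → 11 → 18 → 21).

Steps most likely to fail:

1. Step 1. Capture of the aryne by the aggregated lithium alkoxide may be slower than its consumption by aryllithium 6, or the C8 carbanion may migrate to the more acidic C6 position and lose LiF a second time. Fallback (sets out from 1 and 4, comes back at 11): the ring is closed without an aryne and the prenyl group is placed with a blocking group.
   - Reagent 4 is added to 1 and the adduct is protonated to give rac-1-(2,6-difluoro-4-methoxyphenyl)-3-methylbutane-1,3-diol F1.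
   - KOtBu in DMF at 80 °C closes the pyran ring by intramolecular SNAr of the tertiary alkoxide on either of the two equivalent fluorides, giving rac-5-fluoro-7-methoxy-2,2-dimethyl-3,4-dihydro-2H-chromen-4-ol F2.
   - Catalytic TsOH in toluene at 80 °C dehydrates it to 5-fluoro-7-methoxy-2,2-dimethyl-2H-chromene F3.
   - LiTMP at −78 °C removes the most acidic ring proton (C6–H, between F and OMe), and Me3SiCl blocks this site as (5-fluoro-7-methoxy-2,2-dimethyl-2H-chromen-6-yl)trimethylsilane F4.
   - n-BuLi in THF at 0 °C metalates the only remaining ring C–H (C8), and CuBr·SMe2 with prenyl bromide gives [5-fluoro-7-methoxy-2,2-dimethyl-8-(3-methylbut-2-en-1-yl)-2H-chromen-6-yl]trimethylsilane F5.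
   - TBAF in wet THF removes the silyl group and delivers 11.

2. Step 4. The alkoxide may add to the diketone and the adduct may fragment or rearrange faster than the fluoride at the flanked, twisted ketone is displaced. Fallback (sets out from 11 through 14, comes back at 21): the fluoride is displaced before the second aryl group is introduced.
   - 14 is treated with 12 and quenched after the first addition to give 2-[5-fluoro-7-methoxy-2,2-dimethyl-8-(3-methylbut-2-en-1-yl)-2H-chromen-6-yl]-N-methoxy-N-methyl-2-oxoacetamide F8.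
   - 19 with NaH in DMF gives the ether N-methoxy-2-{7-methoxy-2,2-dimethyl-8-(3-methylbut-2-en-1-yl)-5-[2-(methylsulfonyl)ethoxy]-2H-chromen-6-yl}-N-methyl-2-oxoacetamide F9.
   - F9 loses methyl vinyl sulfone in the same pot to give 2-[5-hydroxy-7-methoxy-2,2-dimethyl-8-(3-methylbut-2-en-1-yl)-2H-chromen-6-yl]-N-methoxy-N-methyl-2-oxoacetamide F10.
   - Excess 13 first forms the magnesium phenoxide, which chelates and deactivates the ketone, and then adds at the Weinreb amide to give rac-1-[5-hydroxy-7-methoxy-2,2-dimethyl-8-(3-methylbut-2-en-1-yl)-2H-chromen-6-yl]-2-[4-(tetrahydro-2H-pyran-2-yloxy)phenyl]ethane-1,2-dione F11.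
   - 2 M HCl in THF removes the THP group and gives 21.

3. Step 3. The first tetrahedral adduct may collapse early, so that the freed ketone is over-added, or the second addition may fail next to the crowded carbon. Fallback (sets out from 11 through 14, comes back at 17): the two-carbon bridge is built one carbon at a time.
   - 14 is acylated with N-methoxy-N-methylacetamide to give 1-[5-fluoro-7-methoxy-2,2-dimethyl-8-(3-methylbut-2-en-1-yl)-2H-chromen-6-yl]ethan-1-one F6.
   - Palladium-catalysed ketone α-arylation with 2-(4-bromophenoxy)tetrahydro-2H-pyran (Pd2(dba)3, Xantphos, NaOtBu, toluene, 80 °C) gives rac-1-[5-fluoro-7-methoxy-2,2-dimethyl-8-(3-methylbut-2-en-1-yl)-2H-chromen-6-yl]-2-[4-(tetrahydro-2H-pyran-2-yloxy)phenyl]ethan-1-one F7.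
   - Aerobic oxidation of the doubly activated methylene (DABCO, air, DMF, 90 °C) gives 17, which is hydrolysed to 18 with 2 M HCl as in step 3.

**Further compounds**
F1 | step 1 | rac-1-(2,6-difluoro-4-methoxyphenyl)-3-methylbutane-1,3-diol | COc1cc(F)c(C(O)CC(C)(C)O)c(F)c1
F2 | step 1 | rac-5-fluoro-7-methoxy-2,2-dimethyl-3,4-dihydro-2H-chromen-4-ol | COc1cc(F)c2C(O)CC(C)(C)Oc2c1
F3 | step 1 | 5-fluoro-7-methoxy-2,2-dimethyl-2H-chromene | COc1cc(F)c2C=CC(C)(C)Oc2c1
F4 | step 1 | (5-fluoro-7-methoxy-2,2-dimethyl-2H-chromen-6-yl)trimethylsilane | COc1cc2OC(C)(C)C=Cc2c(F)c1[Si](C)(C)C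
F5 | step 1 | [5-fluoro-7-methoxy-2,2-dimethyl-8-(3-methylbut-2-en-1-yl)-2H-chromen-6-yl]trimethylsilane | COc1c(CC=C(C)C)c2OC(C)(C)C=Cc2c(F)c1[Si](C)(C)C
F6 | step 3 | 1-[5-fluoro-7-methoxy-2,2-dimethyl-8-(3-methylbut-2-en-1-yl)-2H-chromen-6-yl]ethan-1-one | COc1c(C(C)=O)c(F)c2C=CC(C)(C)Oc2c1CC=C(C)C
F7 | step 3 | rac-1-[5-fluoro-7-methoxy-2,2-dimethyl-8-(3-methylbut-2-en-1-yl)-2H-chromen-6-yl]-2-[4-(tetrahydro-2H-pyran-2-yloxy)phenyl]ethan-1-one | COc1c(C(=O)Cc3ccc(OC4CCCCO4)cc3)c(F)c2C=CC(C)(C)Oc2c1CC=C(C)C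
F8 | step 4 | 2-[5-fluoro-7-methoxy-2,2-dimethyl-8-(3-methylbut-2-en-1-yl)-2H-chromen-6-yl]-N-methoxy-N-methyl-2-oxoacetamide | COc1c(C(=O)C(=O)N(C)OC)c(F)c2C=CC(C)(C)Oc2c1CC=C(C)C
F9 | step 4 | N-methoxy-2-{7-methoxy-2,2-dimethyl-8-(3-methylbut-2-en-1-yl)-5-[2-(methylsulfonyl)ethoxy]-2H-chromen-6-yl}-N-methyl-2-oxoacetamide | COc1c(C(=O)C(=O)N(C)OC)c(OCCS(C)(=O)=O)c2C=CC(C)(C)Oc2c1CC=C(C)C
F10 | step 4 | 2-[5-hydroxy-7-methoxy-2,2-dimethyl-8-(3-methylbut-2-en-1-yl)-2H-chromen-6-yl]-N-methoxy-N-methyl-2-oxoacetamide | COc1c(C(=O)C(=O)N(C)OC)c(O)c2C=CC(C)(C)Oc2c1CC=C(C)C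
F11 | step 4 | rac-1-[5-hydroxy-7-methoxy-2,2-dimethyl-8-(3-methylbut-2-en-1-yl)-2H-chromen-6-yl]-2-[4-(tetrahydro-2H-pyran-2-yloxy)phenyl]ethane-1,2-dione | COc1c(C(=O)C(=O)c3ccc(OC4CCCCO4)cc3)c(O)c2C=CC(C)(C)Oc2c1CC=C(C)C
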